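(The numbers in the tables stem from a simulated flask on assumed constants, noise included.)

Start with the amounts in ash, which has the charges of the south run, so the south readings stand for it. Count each entry in percent of the starting material charged.

| setting | south | east | west | south-west | oak | ash | larch | alder |
|---|---|---|---|---|---|---|---|---|
| starting material | 0.010 M | 0.010 M | 0.010 M | 0.010 M | 0.010 M (fed, over 10 h) | 0.010 M | 0.010 M (in portions, 5, over 10 h) | 0.010 M |
| activator | 9.5 mM | 4.8 mM | 19 mM | 9.5 mM | 9.50 mM | 9.50 mM | 9.50 mM | 9.50 mM (fed, over 10 h) |
| protic impurity | 0.50 mM | 0.50 mM | 0.50 mM | 0.75 mM | 0.500 mM | 0.500 mM | 0.500 mM | 0.500 mM |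
| remark | run made earlier | run made earlier | run made earlier | run made earlier | all else is in the flask from the start; the feed brings no volume worth counting | everything together at the start | first portion at the start, last at 10 h | all else is in the flask from the start; the feed brings no volume worth counting |
| time |  |  |  |  | 25 h | 25 h | 25 h | 25 h |

| run | time / h | ring / % | open dimer / % |
|---|---|---|---|
| south | 4.00 | 8 | 0 |
| south | 8.00 | 17 | 2 |
| south | 12.0 | 28 | 4 |
| south | 15.0 | 31 | 3 |
| south | 20.0 | 38 | 5 |
| south | 25.0 | 42 | 6 |
| east | 3.00 | 2 | 1 |
| east | 6.00 | 8 | 1 |
| east | 10.0 | 13 | 0 |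
| east | 12.0 | 16 | 2 |
| east | 15.0 | 21 | 2 |
| east | 20.0 | 24 | 5 |
| west | 1.33 | 6 | 1 |
| west | 4.00 | 14 | 4 |
| west | 8.00 | 32 | 3 |
| west | 10.0 | 39 | 4 |
| west | 15.0 | 52 | 6 |
| west | 20.0 | 60 | 4 |
| south-west | 2.00 | 4 | 0 |
| south-west | 5.00 | 10 | 0 |
| south-west | 10.0 | 24 | 1 |
| south-west | 15.0 | 34 | 3 |
| south-west | 20.0 | 39 | 3 |

(readings scatter by 1.5 percentage points)

1. the flask with the highest share of ring in ring plus open dimer ("all alike" if they lie within 1.5 percentage points) (oak / ash / larch / alder / all alike)
2. share of ring in ring plus open dimer at the end, oak
3. share of ring in ring plus open dimer at the end, ash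
4. share of ring in ring plus open dimer at the end, larch
5. share of ring in ring plus open dimer at the end, alder

- percent here means starting material units held: one open dimer counts as two

At 25.0 h the ledger has ring 42 % and open dimer 6 %. If each protic impurity takes one starting material, that entry is 5.00 %. The books close with 47.0 % unread. The question concerns two entries, so carry their ratio, a selectivity factor, in powers of ten. Dimer readings are small against the scatter, so pool the earlier runs. Their first readings give ring to open dimer of 9.76, and their later readings give 9.21. Together they give 9.37. So the common logarithm of ring over open dimer, the ring exponent 0.972, means a share of 90.4 %.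

Near that share, the margin of 1.5 percentage points is 0.0747 on the exponent. Early and late readings differ by 0.0254, less than that, although c(starting material) falls during a run. Oak and larch receive their starting material over 10 h, whereas alder holds its whole charge of it from the start and receives activator over 10 h, so dosing pushes c(starting material) in opposite ways in these flasks. I take that push to be of the size of the drift within a run, which stayed under the bar, so I reckon each flask near 90.4 % and call them alike, a judgement the wide scatter on those sums leaves open.

The forecast differs: it names oak, with 90.5 % for oak, 89 % for ash, 90.4 % for larch and 88.5 % for alder, and says “the call is marginal”.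

    starting material + activator → activated form (k = 0.157 M⁻¹ min⁻¹)
    activated form → ring (k = 0.00308 min⁻¹)
    starting material + activated form → open dimer (k = 0.0263 M⁻¹ min⁻¹)
    ring ⇌ isomer of the product (K = 0.370, k = 5.51 × 10⁻⁴ min⁻¹)
    2 starting material → self-condensation product (k = 0.0121 M⁻¹ min⁻¹)
    starting material + protic impurity → quenched substrate (k = 3.36 M⁻¹ min⁻¹)

The flasks give 91.4 % for oak, 90.9 % for ash, 91.6 % for larch and 90.9 % for alder, so the answer is all alike. Larch stands above ash by 0.0370 on the exponent, less than the bar. In ash, the activated form has a half-life of 3.8 h toward ring, shorter than its 44 h toward open dimer at the charged concentrations. That ratio has the logarithm 1.06, beside 0.972. The neighbour of oak with 0.038 M of activator holds ring 68.6 % and open dimer 2.19 %, which stands 0.524 above 0.972, a share of 96.9 %.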